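## Retrosynthetic overview
1. Target 10 is the head-to-head [4+2] homodimer of aryl diene 6. C1–C2 and C5–C6 of the cyclohex-3-ene are cut in one operation, the dimerisation nature is presumed to use. It is run as an enantioselective radical-cation Diels–Alder reaction inside a chiral ion pair rather than thermally, so one step sets both stereocentres.
2. 6 ⇒ 6-bromo-7-methoxycoumarin 4 + isoprene 5 (Heck).
3. 4 ⇒ bromosalicylaldehyde 1 + stabilised ylide 2 (Wittig/lactonisation).
4. Ring order: pyranone ring first (step 1), cyclohexene ring last (step 3).

## Notes before the steps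
- Stereochemistry of the target (cyclohex-3-en-1-yl numbering): C1 (quaternary, bearing CH3 and the styryl arm) is R and C2 (CH-aryl) is S. The aryl group at C2 is trans to the styryl arm and cis to the C1 methyl. The exocyclic alkene is E.
- The anion enantiomer is chosen to give (1R,2S). The sense of induction is checked on the first run (ECD or X-ray). Either enantiomer of the anion is made in the same way from the corresponding BINOL.
- Catalyst of step 3: the pre-formed salt of the 2,4,6-tris(4-methoxyphenyl)pyrylium cation with the IDPi anion. This anion is the imidodiphosphorimidate built from two 3,3′-bis[3,5-bis(trifluoromethyl)phenyl]-BINOL units of the same configuration and two N-SO2CF3 groups.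

## Route

Step 1
Reactants: 1 5-bromo-2-hydroxy-4-methoxybenzaldehyde; 2 ethyl (triphenylphosphoranylidene)acetate (1.2 equiv)
Product: 4 6-bromo-7-methoxy-2H-chromen-2-one, via ethyl (E)-5-bromo-2-hydroxy-4-methoxycinnamate 3 (not isolated)
Conditions: PhNEt2, reflux (215 °C), N2, 3 h
Reagents that add atoms: none
Why: Wittig olefination with the stabilised ylide gives 3, and at 215 °C the cinnamate double bond isomerises from E to Z so that the ortho-phenol closes onto the ester (lactonisation) to give the coumarin; the aryl bromide is inert and no stereocentre is formed.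

Step 2
Reactants: 4 6-bromo-7-methoxy-2H-chromen-2-one; 5 isoprene (6 equiv)
Product: 6 7-methoxy-6-[(1E)-3-methylbuta-1,3-dien-1-yl]-2H-chromen-2-one
Conditions: Pd(OAc)2 (3 mol %), P(o-tol)3 (6 mol %), Et3N (2 equiv), BHT (1 mol %), MeCN (0.1 M), sealed tube, 100 °C, 16 h; store 6 cold and dark
Reagents that add atoms: none
Why: Mizoroki–Heck reaction, in which 4 adds oxidatively to zerovalent palladium, the aryl group is delivered to the CH2 terminus of the monosubstituted double bond of isoprene, and β-hydride elimination of a benzylic hydrogen gives the conjugated E-diene; the 1,2-disubstituted coumarin C3=C4 bond cannot compete with excess isoprene, and dilute 6 does not dimerise appreciably at 100 °C.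

Step 3
Reactants: 6 7-methoxy-6-[(1E)-3-methylbuta-1,3-dien-1-yl]-2H-chromen-2-one (2 molecules)
Product: 10 7-methoxy-6-[(E)-2-[(1R,2S)-2-(7-methoxy-2-oxo-2H-chromen-6-yl)-1,4-dimethylcyclohex-3-en-1-yl]ethenyl]-2H-chromen-2-one, via diene radical cation 7 (not isolated), via open-chain distonic radical cation 8 (not isolated), via cycloadduct radical cation 9 (not isolated)
Conditions: 2,4,6-tris(4-methoxyphenyl)pyrylium IDPi salt (3 mol %, used as whichever enantiomer delivers 10), 2,6-di-tert-butylpyridine (5 mol %), CH2Cl2/PhMe 2:1 (0.15 M), 455 nm LED, −60 °C, Ar, stop at about 90 % conversion; SiO2, then one recrystallisation to raise ee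
Reagents that add atoms: none
Why: Proposed new method: the excited pyrylium (E* about +1.8 V vs SCE) oxidises aryl diene 6 (estimated +1.3 to +1.4 V) to 7, which in this non-polar medium exists only as a contact ion pair with the confined chiral anion; a second, s-cis molecule of 6 attacks CH2 to CH2 to give the doubly aryl-allyl-stabilised 8, and its 1,6-closure (benzylic carbon onto the tertiary allyl terminus) creates C1 and C2 in one event inside the anion pocket, with the long styryl arm exo, away from the ortho-methoxyaryl group (aryl trans to styryl, methyl endo), and with the anion selecting the enantiotopic face pair; 9, being a less easily oxidised and neopentyl-shielded styrene, passes its hole to fresh 6 together with the anion (chain), so every cycloaddition occurs in a chiral ion pair and there is no thermal background at −60 °C; any [2+2] adduct formed from s-trans 6 reopens under hole catalysis and drains to the cyclohexene; the closest known reaction types are the photoredox or aminium-salt radical-cation Diels–Alder reaction and asymmetric counteranion-directed photoredox cycloadditions of styrene radical cations, here extended to a diene homodimerisation that builds a quaternary centre.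

## Compound list
1 | 5-bromo-2-hydroxy-4-methoxybenzaldehyde | COc1cc(O)c(C=O)cc1Br | starting material
2 | ethyl (triphenylphosphoranylidene)acetate | CCOC(=O)C=P(c1ccccc1)(c1ccccc1)c1ccccc1 | starting material
3 | ethyl (E)-3-(5-bromo-2-hydroxy-4-methoxyphenyl)prop-2-enoate | CCOC(=O)/C=C/c1cc(Br)c(OC)cc1O | intermediate
4 | 6-bromo-7-methoxy-2H-chromen-2-one | COc1cc2oc(=O)ccc2cc1Br | intermediate
5 | isoprene (2-methylbuta-1,3-diene) | C=CC(C)=C | starting material
6 | 7-methoxy-6-[(1E)-3-methylbuta-1,3-dien-1-yl]-2H-chromen-2-one | COc1cc2oc(=O)ccc2cc1/C=C/C(C)=C | intermediate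
7 | radical cation of 6 (drawn as the C3 cation/C4 radical resonance form) | COc1cc2oc(=O)ccc2cc1/C=C/[C+](C)[CH2] | intermediate
8 | tail-to-tail open-chain distonic radical cation (one aryl-allyl cation, one aryl-allyl radical) | COc1cc2oc(=O)ccc2cc1/C=C/[C+](C)CC[C](C)/C=C/c1cc2ccc(=O)oc2cc1OC | intermediate
9 | radical cation of 10 (hole drawn on the styryl unit) | COc1cc2oc(=O)ccc2cc1[CH+][CH][C@@]1(C)CCC(C)=C[C@@H]1c1cc2ccc(=O)oc2cc1OC | intermediate
10 | 7-methoxy-6-[(E)-2-[(1R,2S)-2-(7-methoxy-2-oxo-2H-chromen-6-yl)-1,4-dimethylcyclohex-3-en-1-yl]ethenyl]-2H-chromen-2-one | COc1cc2oc(=O)ccc2cc1/C=C/[C@@]1(C)CCC(C)=C[C@@H]1c1cc2ccc(=O)oc2cc1OC | target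

## Count and risks
Total step count: 3. Longest linear sequence: 3.

**Most likely to fail: step 3.** The risks are the ee, the exo/endo ratio, and oligomerisation or over-oxidation.
- The fallback sets out from 6 and comes back at 10. It gives up asymmetric catalysis for a thermal pericyclic dimerisation followed by resolution.
- 6 is heated at 1 M in o-xylene with 1 mol % BHT at 140 °C under Ar.
- The 1-aryl ("ortho") and 3-methyl ("para") directing effects both favour the same head-to-head regioisomer.
- The trans dimer is obtained as a racemate, that is 10 together with its mirror image, the (1S,2R)-dimer F1.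
- Preparative SFC on an amylose tris(3,5-dimethylphenylcarbamate) phase separates 10 from F1. The absolute configuration is assigned by ECD.

**Second: step 2.** The risks are the regiochemistry of insertion into isoprene, its volatility, and loss of 6 at 100 °C.
- The fallback sets out from 4 and comes back at 6. It installs the C5 unit as an allylic alcohol instead of as a diene.
- Heck coupling of 4 with 2-methylbut-3-en-2-ol uses Pd(OAc)2, P(o-tol)3 and Et3N in MeCN at 90 °C. This alkene has only one possible insertion site, and the product is suberenol F2.
- F2 is dehydrated with p-TsOH·H2O (2 mol %) and 4 Å sieves in toluene at 60 °C to give 6.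

**Third: step 1.** The risk is incomplete E to Z isomerisation and lactonisation, or tar formation at 215 °C.
- The fallback sets out from 1 and comes back at 4. It replaces the olefination by condensation and decarboxylation.
- Knoevenagel condensation of 1 with Meldrum's acid (cat. piperidinium acetate, EtOH, reflux) closes the lactone directly and gives 6-bromo-7-methoxy-2-oxo-2H-chromene-3-carboxylic acid F3.
- Protodecarboxylation of F3 with Ag2CO3 (10 mol %) and AcOH (5 mol %) in DMSO at 120 °C gives 4.

## Further compounds
F1 | step 3 | 7-methoxy-6-[(E)-2-[(1S,2R)-2-(7-methoxy-2-oxo-2H-chromen-6-yl)-1,4-dimethylcyclohex-3-en-1-yl]ethenyl]-2H-chromen-2-one (mirror image of 10) | COc1cc2oc(=O)ccc2cc1/C=C/[C@]1(C)CCC(C)=C[C@H]1c1cc2ccc(=O)oc2cc1OC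
F2 | step 2 | suberenol, 6-[(1E)-3-hydroxy-3-methylbut-1-en-1-yl]-7-methoxy-2H-chromen-2-one | COc1cc2oc(=O)ccc2cc1/C=C/C(C)(C)O
F3 | step 1 | 6-bromo-7-methoxy-2-oxo-2H-chromene-3-carboxylic acid | COc1cc2oc(=O)c(C(=O)O)cc2cc1Br
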